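**Count what stays.** The green run is slow: after 15.0 h it still shows 45.7% of its G. So you do better to count what is left than what is made.

| flask | G | E | remark | time |
|---|---|---|---|---|
| teal | 2 M | 0.53 equiv | run made earlier |  |
| red | 2 M | 0.79 equiv | run made earlier |  |
| green | 1 M | 1.05 equiv | run made earlier |  |
| flask | 2.0 M | 1.05 equiv |  | 12 h |

- teal (time / h: Z / %, J / %, G / %): 0.833: 2.7, 0.7, 93.2; 2.00: 4.1, 0, 86.3; 4.00: 6.1, 1.1, 77.6; 6.00: 7.6, 2.3, 70.8; 8.00: 8.8, 3.4, 67.4; 12.0: 6.8, 3.4, 61.0; 15.0: 5.9, 5.4, 57.7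
- red (time / h: Z / %, J / %, G / %): 0.833: 2.4, 0.6, 90.2; 2.00: 6.0, 0.7, 79.5; 4.00: 9.1, 0.7, 66.7; 6.00: 9.7, 2.8, 58.9; 8.00: 10.2, 2.3, 53.0; 12.0: 9.5, 5.5, 46.7; 15.0: 8.5, 6.8, 42.8
- green (time / h: Z / %, J / %, G / %): 1.00: 2.6, 0.8, 91.0; 2.00: 4.8, 1.7, 84.9; 4.00: 6.9, 0.6, 74.2; 8.00: 9.6, 3.1, 59.0; 15.0: 9.0, 7.1, 45.7

(each reading ± 0.5 percentage points)

- amount of Z in the flask at 12 h, in percent of the G charged
- amount of J in the flask at 12 h, in percent of the G charged

- steps under discussion: G + E <-> Z; G + E -> L; G + E -> D; Z -> J; G -> Q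

**Loss constant.** In the flask, E stands at 1.05 equiv, so G is the limiting reagent. The steps that consume G, G to Q apart, take E with it, one for one, so at this ratio [E] should track [G] and the loss should look second order. Take the loss constant: the rise in the reciprocal of [G] per hour. The green run, charged at the same ratio, gives a reading of 0.0792 M⁻¹ h⁻¹.

**The ledger.** Enter each mole of G charged. For G left, you need one over (one plus constant times starting [G] times time), which I reckon at 34.5%, or 0.689 M. The forecast's own [G] is higher, 0.72 M. It enters Z at 11.7% (10.3% to 13.2%) and J at 6.8% (5.3% to 8.4%), reasoning that “Late Z looks quasi-equilibrated”. The books close with an unread rest of 47.0%, owed to L, D and Q.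

**The flask.** It gives Z 11.3% and J 6.81%, both inside the forecast's ranges.

    G + E ⇌ Z (K = 0.570 M⁻¹, k = 8.00 × 10⁻⁶ M⁻¹ s⁻¹)
    G + E → L (k = 5.90 × 10⁻⁶ M⁻¹ s⁻¹)
    G + E → D (k = 9.80 × 10⁻⁶ M⁻¹ s⁻¹)
    Z → J (k = 1.50 × 10⁻⁵ s⁻¹)
    G → Q (k = 1.40 × 10⁻⁸ s⁻¹)

**What stood.** The flask holds 33.9% of its G against the 34.5% reckoned from 0.0792 M⁻¹ h⁻¹. At 12.0 h in the flask, Z is made at 0.314 of the rate at which it is used up, each step taken net, which is less than parity. Z stood at 12.5% at 6.00 h and at 11.3% at 12.0 h. For the neighbour charged with 0.50 M of G, at the same equivalents and time, the same constant gives 67.8% left, and that neighbour still holds 67% of its G.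

The earlier runs and the new flask come from a simulation for an exercise; noise was put on by code.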